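**Retrosynthetic overview**
1. The C14 aldehyde is carried as a silyl ether and unveiled last (desilylation, then allylic oxidation).
2. Key disconnection: the C5–C6 bond together with the lactone C–O bond, back to an acyclic (Z)-iodoalkenyl aldehyde. One Nozaki–Hiyama–Kishi/lactonisation cascade closes ring A (ten-membered carbocycle) and then ring B (methylidene γ-lactone). This works because C6 is both the allylic carbinol carbon next to the C4=C5 olefin and the γ-carbon of the C12 ester (C6–C7–C11–C12), and because both ring-A olefins (C1=C10, C4=C5) are cis within the ring and fold the chain.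
3. C7–C8 is cut next: a chelation-controlled indium Barbier reaction of an α-hydroxy lactol with a (Z)-2-(bromomethyl)enoate sets C7 and C8 and brings in C6 (as acetal) and the acrylate C11–C13.
4. The lactol (C8, C9, C10, C14) comes from dimethyl L-malate, which supplies the C9 configuration; dianion aldol with the C1–C5 aldehyde and a Stobbe-type ring opening give the C1=C10 olefin.
5. The (Z)-vinyl iodide C4=C5 comes from anti-carbometalation/iodination of pent-4-yn-1-ol; rings form in the order A, then B, both in the key step.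

Key step: step 13

Remark: germacrane numbering is used (C1–C10 ring A, C11–C13 methylidene-lactone carbons, C14 formyl carbon, C15 methyl). The target is read as the (6R,7S,8S,9S)-6,12-olide with 1(10)E and 4Z olefins, both cis within ring A.

**Step 1**
Reactants: 1 pent-4-yn-1-ol
Product: 4 (4Z)-5-iodo-4-methylpent-4-en-1-ol, via (E)-alkenylalane 2 (not isolated), via (Z)-alkenylalane 3 (not isolated)
Conditions: Me3Al (3 equiv), Cp2ZrCl2 (0.25 equiv), (CH2Cl)2, 23 °C; AlCl3 (0.5 equiv), 50 °C; I2, THF, −30 to 0 °C; aq. K2CO3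
Reagents that add atoms: trimethylaluminium C[Al](C)C; iodine II
Why: Zirconium-catalysed syn-carboalumination puts methyl on C4 and aluminium on C5, heating with AlCl3 lets the alkenylalane isomerise to the alkoxide-chelated (Z)-isomer (anti-carbometalation of ω-alkynols), and iodinolysis with retention gives the (4Z)-vinyl iodide.

**Step 2**
Reactants: 4 (4Z)-5-iodo-4-methylpent-4-en-1-ol
Product: 5 (4Z)-5-iodo-4-methylpent-4-enal
Conditions: Dess–Martin periodinane (1.2 equiv), CH2Cl2, 0 °C to rt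
Reagents that add atoms: none
Why: Dess–Martin oxidation of the primary alcohol stops at the aldehyde and leaves the vinyl iodide untouched; no stereocentre is involved.

**Step 3**
Reactants: 6 dimethyl (2S)-2-hydroxybutanedioate (dimethyl L-malate); 5 (4Z)-5-iodo-4-methylpent-4-enal
Product: 9 methyl (4S)-4-hydroxy-2-[(3Z)-4-iodo-3-methylbut-3-en-1-yl]-5-oxooxolane-3-carboxylate (mixture of C2/C3 epimers), via dilithium alkoxide-enolate 7 (not isolated), via open-chain aldol adduct 8 (not isolated)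
Conditions: LDA (2.2 equiv), THF, −78 to −20 °C; 5, −78 °C; AcOH; then CSA (cat.), CH2Cl2, rt
Reagents that add atoms: none
Why: Fráter–Seebach-type dianion aldol: the alkoxide-enolate of the malate adds through C10 to the aldehyde without touching the C9 carbinol centre (source of the 9S configuration), and acid closes the new hydroxyl onto the C8 ester as a γ-lactone (5-exo-trig); the two new stereocentres are erased in step 4.

**Step 4**
Reactants: 9 methyl (4S)-4-hydroxy-2-[(3Z)-4-iodo-3-methylbut-3-en-1-yl]-5-oxooxolane-3-carboxylate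
Product: 10 (2S,3E,7Z)-2-hydroxy-8-iodo-3-(methoxycarbonyl)-7-methylocta-3,7-dienoic acid
Conditions: DBU (3 equiv), CH2Cl2, 0 °C to rt; aq. HCl
Reagents that add atoms: none
Why: E1cB ring opening of a paraconic ester (the second stage of a Stobbe condensation): deprotonation at C10 expels the lactone carboxylate rather than the free C9 hydroxyl and should give the conjugated alkylidene with the chain trans to CO2Me (C2 cis to C9), while C9, now next to a carboxylate, is not enolised.

**Step 5**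
Reactants: 10 (2S,3E,7Z)-2-hydroxy-8-iodo-3-(methoxycarbonyl)-7-methylocta-3,7-dienoic acid
Product: 12 (3S,4Z)-3-hydroxy-4-[(4Z)-5-iodo-4-methylpent-4-en-1-ylidene]oxolan-2-one, via hydroxy acid 11 (not isolated)
Conditions: DIBAL-H (5 equiv), THF, −78 to −30 °C; 2 M HCl, rt
Reagents that add atoms: none
Why: DIBAL-H reduces the conjugated methyl ester by 1,2-addition to the allylic alcohol while the aluminium carboxylate is inert at low temperature (reduction–lactonisation of Stobbe half-esters), and acid closes the γ-lactone onto C8; C9 is not touched.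

**Step 6**
Reactants: 12 (3S,4Z)-3-hydroxy-4-[(4Z)-5-iodo-4-methylpent-4-en-1-ylidene]oxolan-2-one
Product: 13 (3S,4Z)-4-[(4Z)-5-iodo-4-methylpent-4-en-1-ylidene]oxolane-2,3-diol (anomeric mixture)
Conditions: DIBAL-H (2.2 equiv), CH2Cl2, −78 °C; aq. Rochelle salt
Reagents that add atoms: none
Why: Partial reduction of a γ-lactone to the lactol by DIBAL-H at −78 °C through the stable aluminium hemiacetal; the lactol is the masked form of the sensitive α-hydroxy-β,γ-unsaturated aldehyde.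

**Step 7**
Reactants: 14 methyl prop-2-enoate; 15 2,2-dimethoxyacetaldehyde
Product: 16 methyl 3-hydroxy-4,4-dimethoxy-2-methylidenebutanoate (racemic)
Conditions: DABCO (0.5 equiv), 1,4-dioxane/H2O (1:1), rt
Reagents that add atoms: none
Why: Morita–Baylis–Hillman reaction of an activated α,α-dialkoxy aldehyde with an acrylate; the carbinol stereocentre is lost in step 8.

**Step 8**
Reactants: 16 methyl 3-hydroxy-4,4-dimethoxy-2-methylidenebutanoate
Product: 17 methyl (2Z)-2-(bromomethyl)-4,4-dimethoxybut-2-enoate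
Conditions: NBS (1.2 equiv), Me2S (1.3 equiv), CH2Cl2, 0 °C to rt
Reagents that add atoms: N-bromosuccinimide O=C1CCC(=O)N1Br
Why: Corey–Kim-type activation of the allylic alcohol by the bromosulfonium salt and SN2′ attack of bromide give the rearranged primary allylic bromide, for which the (Z)-isomer (CH(OMe)2 trans to CO2Me) is the usual outcome with Baylis–Hillman alcohols.

**Step 9**
Reactants: 13 (3S,4Z)-4-[(4Z)-5-iodo-4-methylpent-4-en-1-ylidene]oxolane-2,3-diol; 17 methyl (2Z)-2-(bromomethyl)-4,4-dimethoxybut-2-enoate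
Product: 18 methyl (3R,4S,5S,6Z,10Z)-3-(dimethoxymethyl)-4,5-dihydroxy-6-(hydroxymethyl)-11-iodo-10-methyl-2-methylideneundeca-6,10-dienoate
Conditions: In powder (2 equiv), THF/H2O (1:1), rt
Reagents that add atoms: none
Why: Indium-mediated Barbier allylation in water (as used for lactols of unprotected sugars): the lactol opens to the α-hydroxy aldehyde, the allylindium from 17 attacks through its γ-carbon (SE2′) and regenerates the 2-methylidene ester, chelation of indium between the C9 hydroxyl and the aldehyde oxygen should give the 8,9-syn diol, and the (Z)-γ-substituent should give the 7,8-syn relationship typical of (Z)-2-(bromomethyl)alk-2-enoates.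

**Step 10**
Reactants: 18 methyl (3R,4S,5S,6Z,10Z)-3-(dimethoxymethyl)-4,5-dihydroxy-6-(hydroxymethyl)-11-iodo-10-methyl-2-methylideneundeca-6,10-dienoate
Product: 19 methyl (3R,4S,5S,6Z,10Z)-6-({[tert-butyl(diphenyl)silyl]oxy}methyl)-3-(dimethoxymethyl)-4,5-dihydroxy-11-iodo-10-methyl-2-methylideneundeca-6,10-dienoate
Conditions: TBDPSCl (1.05 equiv), imidazole (2.2 equiv), CH2Cl2, 0 °C
Reagents that add atoms: tert-butyl(chloro)diphenylsilane CC(C)(C)[Si](Cl)(c1ccccc1)c1ccccc1
Why: Silylation with the bulky chlorosilane is selective for the primary allylic C14 hydroxyl over the two secondary hydroxyls; no stereocentre is affected.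

**Step 11**
Reactants: 19 methyl (3R,4S,5S,6Z,10Z)-6-({[tert-butyl(diphenyl)silyl]oxy}methyl)-3-(dimethoxymethyl)-4,5-dihydroxy-11-iodo-10-methyl-2-methylideneundeca-6,10-dienoate
Product: 20 methyl (3R,4S,5S,6Z,10Z)-6-({[tert-butyl(diphenyl)silyl]oxy}methyl)-3-(dimethoxymethyl)-11-iodo-10-methyl-2-methylidene-4,5-bis[(2-methylpropanoyl)oxy]undeca-6,10-dienoate
Conditions: (iPrCO)2O (4 equiv), Et3N, DMAP (0.2 equiv), CH2Cl2, 0 °C to rt
Reagents that add atoms: 2-methylpropanoic anhydride CC(C)C(=O)OC(=O)C(C)C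
Why: DMAP-catalysed acyl transfer esterifies both secondary hydroxyls with retention at C8 and C9 and should outrun lactonisation of O8 onto the C12 ester.

**Step 12**
Reactants: 20 methyl (3R,4S,5S,6Z,10Z)-6-({[tert-butyl(diphenyl)silyl]oxy}methyl)-3-(dimethoxymethyl)-11-iodo-10-methyl-2-methylidene-4,5-bis[(2-methylpropanoyl)oxy]undeca-6,10-dienoate
Product: 21 methyl (3R,4S,5S,6Z,10Z)-6-({[tert-butyl(diphenyl)silyl]oxy}methyl)-3-formyl-11-iodo-10-methyl-2-methylidene-4,5-bis[(2-methylpropanoyl)oxy]undeca-6,10-dienoate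
Conditions: LiBF4 (2 equiv), MeCN/H2O (50:1), rt; used crude at once
Reagents that add atoms: water O
Why: Lewis-acid-assisted acetal hydrolysis under nearly neutral conditions spares the silyl ether and the esters and limits enolisation of the β,γ-unsaturated aldehyde (C7 epimerisation, conjugation).

**Step 13**
Reactants: 21 methyl (3R,4S,5S,6Z,10Z)-6-({[tert-butyl(diphenyl)silyl]oxy}methyl)-3-formyl-11-iodo-10-methyl-2-methylidene-4,5-bis[(2-methylpropanoyl)oxy]undeca-6,10-dienoate
Product: 23 (3aS,4S,5S,6Z,10Z,11aR)-6-({[tert-butyl(diphenyl)silyl]oxy}methyl)-10-methyl-3-methylidene-2-oxo-2,3,3a,4,5,8,9,11a-octahydrocyclodeca[b]furan-4,5-diyl bis(2-methylpropanoate), via chromium alkoxide of hydroxy ester 22 (not isolated)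
Conditions: CrCl2 (15 equiv), NiCl2 (0.15 equiv), degassed DMSO/THF (3:1), 25 °C, 2 mM final concentration, 21 added over 12 h; aq. NH4Cl
Reagents that add atoms: none
Why: Divalent chromium reduces NiCl2 to zerovalent nickel, which inserts into the C5–I bond; transmetalation gives a (Z)-alkenylchromium species (trivalent chromium) that adds to the C6 aldehyde, and the chromium alkoxide so formed is acylated by the C12 methyl ester. The closest known reaction is the Nozaki–Hiyama–Kishi macrocyclisation of iodoalkenyl aldehydes, a reductive union of two electrophilic carbons, followed by the lactonisation known from chromium-mediated syntheses of α-methylidene γ-lactones. Ring A closes by a 10-exo-trig carbonyl addition that the two ring-cis olefins (C1=C10 and C4=C5) make feasible by folding the chain, and ring B closes by 5-exo-trig acyl substitution. C6 is controlled by the C7 stereocentre: Felkin–Anh attack anti to the C8 branch, reinforced by the 1,3-anti preference of the β-acyloxy group at C8, should give the (6R) alcohol and hence the trans-fused lactone. The step needs chemoselectivity for the aldehyde over three esters and an acrylate, which organochromium reagents provide, and cyclisation over oligomerisation and protodeiodination, which high dilution and slow addition of 21 to excess CrCl2 should secure; the (Z)-alkenyl geometry is retained in the nickel-to-chromium exchange.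

**Step 14**
Reactants: 23 (3aS,4S,5S,6Z,10Z,11aR)-6-({[tert-butyl(diphenyl)silyl]oxy}methyl)-10-methyl-3-methylidene-2-oxo-2,3,3a,4,5,8,9,11a-octahydrocyclodeca[b]furan-4,5-diyl bis(2-methylpropanoate)
Product: 24 (3aS,4S,5S,6Z,10Z,11aR)-6-(hydroxymethyl)-10-methyl-3-methylidene-2-oxo-2,3,3a,4,5,8,9,11a-octahydrocyclodeca[b]furan-4,5-diyl bis(2-methylpropanoate)
Conditions: HF·pyridine, pyridine/THF, 0 °C to rt
Reagents that add atoms: none
Why: Buffered HF·pyridine cleaves the silyl ether under mildly acidic conditions, which avoid the acyl shift from O9 to O14 and the conjugate additions to the methylidene lactone that basic fluoride could cause.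

**Step 15**
Reactants: 24 (3aS,4S,5S,6Z,10Z,11aR)-6-(hydroxymethyl)-10-methyl-3-methylidene-2-oxo-2,3,3a,4,5,8,9,11a-octahydrocyclodeca[b]furan-4,5-diyl bis(2-methylpropanoate)
Product: 25 (3aS,4S,5S,6E,10Z,11aR)-6-formyl-10-methyl-3-methylidene-2-oxo-2,3,3a,4,5,8,9,11a-octahydrocyclodeca[b]furan-4,5-diyl bis(2-methylpropanoate) (CNP0305839.3)
Conditions: MnO2 (20 equiv), CH2Cl2, rt
Reagents that add atoms: none
Why: MnO2 oxidises only the primary allylic alcohol to the conjugated aldehyde, whose geometry (formyl trans to C2) is already the thermodynamic one; esters and the methylidene lactone are inert.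

**Compound list**
1 | pent-4-yn-1-ol | C#CCCCO | starting material
2 | {[(4E)-5-(dimethylalumanyl)-4-methylpent-4-en-1-yl]oxy}(dimethyl)alumane | C[Al](C)OCCC/C(C)=C/[Al](C)C | intermediate
3 | {[(4Z)-5-(dimethylalumanyl)-4-methylpent-4-en-1-yl]oxy}(dimethyl)alumane | C[Al](C)OCCC/C(C)=C\[Al](C)C | intermediate
4 | (4Z)-5-iodo-4-methylpent-4-en-1-ol | OCCC/C(C)=C\I | intermediate
5 | (4Z)-5-iodo-4-methylpent-4-enal | O=CCC/C(C)=C\I | intermediate
6 | dimethyl (2S)-2-hydroxybutanedioate (dimethyl L-malate) | COC(=O)C[C@H](O)C(=O)OC | starting material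
7 | dilithium alkoxide-enolate of 6 | [Li]OC(OC)=C[C@H](O[Li])C(=O)OC | intermediate
8 | dimethyl (2S)-2-hydroxy-3-[(4Z)-1-hydroxy-5-iodo-4-methylpent-4-en-1-yl]butanedioate (epimer mixture) | COC(=O)C(C(O)CC/C(C)=C\I)[C@H](O)C(=O)OC | intermediate
9 | methyl (4S)-4-hydroxy-2-[(3Z)-4-iodo-3-methylbut-3-en-1-yl]-5-oxooxolane-3-carboxylate (C2/C3 epimers) | COC(=O)C1[C@H](O)C(=O)OC1CC/C(C)=C\I | intermediate
10 | (2S,3E,7Z)-2-hydroxy-8-iodo-3-(methoxycarbonyl)-7-methylocta-3,7-dienoic acid | COC(=O)/C(=C/CC/C(C)=C\I)[C@H](O)C(=O)O | intermediate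
11 | (2S,3Z,7Z)-2-hydroxy-3-(hydroxymethyl)-8-iodo-7-methylocta-3,7-dienoic acid | OC/C(=C/CC/C(C)=C\I)[C@H](O)C(=O)O | intermediate
12 | (3S,4Z)-3-hydroxy-4-[(4Z)-5-iodo-4-methylpent-4-en-1-ylidene]oxolan-2-one | O1C/C(=C/CC/C(C)=C\I)[C@H](O)C1=O | intermediate
13 | (3S,4Z)-4-[(4Z)-5-iodo-4-methylpent-4-en-1-ylidene]oxolane-2,3-diol (anomeric mixture) | O1C/C(=C/CC/C(C)=C\I)[C@H](O)C1O | intermediate
14 | methyl prop-2-enoate | C=CC(=O)OC | starting material
15 | 2,2-dimethoxyacetaldehyde | COC(OC)C=O | starting material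
16 | methyl 3-hydroxy-4,4-dimethoxy-2-methylidenebutanoate (racemic) | COC(=O)C(=C)C(O)C(OC)OC | intermediate
17 | methyl (2Z)-2-(bromomethyl)-4,4-dimethoxybut-2-enoate | BrC/C(C(=O)OC)=C\C(OC)OC | intermediate
18 | methyl (3R,4S,5S,6Z,10Z)-3-(dimethoxymethyl)-4,5-dihydroxy-6-(hydroxymethyl)-11-iodo-10-methyl-2-methylideneundeca-6,10-dienoate | I/C=C(/C)CC/C=C(/CO)[C@H](O)[C@@H](O)[C@@H](C(=C)C(=O)OC)C(OC)OC | intermediate
19 | methyl (3R,4S,5S,6Z,10Z)-6-({[tert-butyl(diphenyl)silyl]oxy}methyl)-3-(dimethoxymethyl)-4,5-dihydroxy-11-iodo-10-methyl-2-methylideneundeca-6,10-dienoate | I/C=C(/C)CC/C=C(/CO[Si](c1ccccc1)(c1ccccc1)C(C)(C)C)[C@H](O)[C@@H](O)[C@@H](C(=C)C(=O)OC)C(OC)OC | intermediate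
20 | methyl (3R,4S,5S,6Z,10Z)-6-({[tert-butyl(diphenyl)silyl]oxy}methyl)-3-(dimethoxymethyl)-11-iodo-10-methyl-2-methylidene-4,5-bis[(2-methylpropanoyl)oxy]undeca-6,10-dienoate | I/C=C(/C)CC/C=C(/CO[Si](c1ccccc1)(c1ccccc1)C(C)(C)C)[C@H](OC(=O)C(C)C)[C@@H](OC(=O)C(C)C)[C@@H](C(=C)C(=O)OC)C(OC)OC | intermediate
21 | methyl (3R,4S,5S,6Z,10Z)-6-({[tert-butyl(diphenyl)silyl]oxy}methyl)-3-formyl-11-iodo-10-methyl-2-methylidene-4,5-bis[(2-methylpropanoyl)oxy]undeca-6,10-dienoate | I/C=C(/C)CC/C=C(/CO[Si](c1ccccc1)(c1ccccc1)C(C)(C)C)[C@H](OC(=O)C(C)C)[C@@H](OC(=O)C(C)C)[C@@H](C(=C)C(=O)OC)C=O | intermediate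
22 | methyl 2-[(1S,2R,3Z,7Z,9S,10S)-8-({[tert-butyl(diphenyl)silyl]oxy}methyl)-2-hydroxy-4-methyl-9,10-bis[(2-methylpropanoyl)oxy]cyclodeca-3,7-dien-1-yl]prop-2-enoate (formed as its chromium alkoxide) | O[C@@H]1/C=C(/C)CC/C=C(/CO[Si](c2ccccc2)(c2ccccc2)C(C)(C)C)[C@H](OC(=O)C(C)C)[C@@H](OC(=O)C(C)C)[C@H]1C(=C)C(=O)OC | intermediate
23 | (3aS,4S,5S,6Z,10Z,11aR)-6-({[tert-butyl(diphenyl)silyl]oxy}methyl)-10-methyl-3-methylidene-2-oxo-2,3,3a,4,5,8,9,11a-octahydrocyclodeca[b]furan-4,5-diyl bis(2-methylpropanoate) | C=C1C(=O)O[C@@H]2/C=C(/C)CC/C=C(/CO[Si](c3ccccc3)(c3ccccc3)C(C)(C)C)[C@H](OC(=O)C(C)C)[C@@H](OC(=O)C(C)C)[C@@H]12 | intermediate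
24 | (3aS,4S,5S,6Z,10Z,11aR)-6-(hydroxymethyl)-10-methyl-3-methylidene-2-oxo-2,3,3a,4,5,8,9,11a-octahydrocyclodeca[b]furan-4,5-diyl bis(2-methylpropanoate) | C=C1C(=O)O[C@@H]2/C=C(/C)CC/C=C(/CO)[C@H](OC(=O)C(C)C)[C@@H](OC(=O)C(C)C)[C@@H]12 | intermediate
25 | (3aS,4S,5S,6E,10Z,11aR)-6-formyl-10-methyl-3-methylidene-2-oxo-2,3,3a,4,5,8,9,11a-octahydrocyclodeca[b]furan-4,5-diyl bis(2-methylpropanoate) | C=C1C(=O)O[C@@H]2/C=C(/C)CC/C=C(/C=O)[C@H](OC(=O)C(C)C)[C@@H](OC(=O)C(C)C)[C@@H]12 | target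

**Step count**
Total: 15 steps. Longest linear sequence: 13 steps (steps 1–6 and 9–15).

**Steps most likely to fail**

1. Step 13. Ring closure to the ten-membered ring may be slow enough that protodeiodination and oligomerisation take over. The β-acyloxy, β,γ-unsaturated aldehyde may lose isobutyric acid or epimerise at C7 before it cyclises. Facial selectivity at C6 may be low, and the C6 alkoxide may take the isobutyryl group from O8 instead of lactonising. The fallback keeps the same bond formation but ties O8 and O9 into a temporary trans-dioxolane; this removes the acyloxy leaving group and the acyl-shift pathway and restricts rotation about C8–C9. It sets out from 19. 2,2-Dimethoxypropane with PPTS gives methyl (3R)-3-[(4S,5S)-5-[(2Z,6Z)-1-{[tert-butyl(diphenyl)silyl]oxy}-7-iodo-6-methylhepta-2,6-dien-2-yl]-2,2-dimethyl-1,3-dioxolan-4-yl]-4,4-dimethoxy-2-methylidenebutanoate F1. LiBF4 in wet MeCN cleaves the dimethyl acetal to methyl (3R)-3-[(4S,5S)-5-[(2Z,6Z)-1-{[tert-butyl(diphenyl)silyl]oxy}-7-iodo-6-methylhepta-2,6-dien-2-yl]-2,2-dimethyl-1,3-dioxolan-4-yl]-2-methylidene-4-oxobutanoate F2. CrCl2/NiCl2 under the conditions of step 13 gives the 8,9-O-isopropylidene macrocyclic lactone (3aS,4S,5S,11aR; 6Z,10Z) F3. Aqueous AcOH (80%, 40 °C) gives (3aR,4S,5S,6Z,10Z,11aR)-6-({[tert-butyl(diphenyl)silyl]oxy}methyl)-4,5-dihydroxy-10-methyl-3-methylidene-3a,4,5,8,9,11a-hexahydrocyclodeca[b]furan-2(3H)-one F4. Acylation of F4 with (iPrCO)2O/DMAP returns to the route at 23.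

2. Step 9. The simple (C7/C8) or the facial (C8/C9) diastereoselection of the indium reaction may be low or opposite. The allylindium may lose methoxide by β-elimination, and O8 may lactonise onto C12 before it is acylated. The fallback replaces the cyclic indium transition state by a Lewis-acid-mediated open one with Cram-chelate control. It sets out from 12. 4-Methoxybenzyl trichloroacetimidate with La(OTf)3 (cat.) gives (3S,4Z)-4-[(4Z)-5-iodo-4-methylpent-4-en-1-ylidene]-3-[(4-methoxyphenyl)methoxy]oxolan-2-one F5. Me(MeO)NH·HCl/Me3Al opens the lactone to (2S,3Z,7Z)-3-(hydroxymethyl)-8-iodo-N-methoxy-2-[(4-methoxyphenyl)methoxy]-N,7-dimethylocta-3,7-dienamide F6. TBDPSCl/imidazole gives (2S,3Z,7Z)-3-({[tert-butyl(diphenyl)silyl]oxy}methyl)-8-iodo-N-methoxy-2-[(4-methoxyphenyl)methoxy]-N,7-dimethylocta-3,7-dienamide F7. DIBAL-H at −78 °C gives (2S,3Z,7Z)-3-({[tert-butyl(diphenyl)silyl]oxy}methyl)-8-iodo-2-[(4-methoxyphenyl)methoxy]-7-methylocta-3,7-dienal F8. Bromide 17 and Bu3SnLi give methyl (2Z)-4,4-dimethoxy-2-[(tributylstannyl)methyl]but-2-enoate F9. MgBr2·OEt2 in CH2Cl2 then adds F9 to F8 (chelate control for 8,9-syn, antiperiplanar SE2′ for 7,8-syn) to give methyl (3R,4S,5S,6Z,10Z)-6-({[tert-butyl(diphenyl)silyl]oxy}methyl)-3-(dimethoxymethyl)-4-hydroxy-11-iodo-5-[(4-methoxyphenyl)methoxy]-10-methyl-2-methylideneundeca-6,10-dienoate F10. DDQ in CH2Cl2/pH 7 buffer removes the 4-methoxybenzyl group and returns to the route at 19.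

3. Step 4. The ring opening may be slow with an amidine base, and under stronger base retro-aldol cleavage of the C9–C10 bond, drift of the olefin out of conjugation or erosion of the olefin geometry may compete. The fallback builds the alkylidene succinate by olefination and introduces the C9 hydroxyl afterwards. It sets out from 5. Wittig reaction with dimethyl 2-(triphenylphosphoranylidene)butanedioate (toluene, 80 °C) gives dimethyl (2E)-2-[(4Z)-5-iodo-4-methylpent-4-en-1-ylidene]butanedioate F11. KHMDS at −78 °C, then the enantiomer of (camphorsulfonyl)oxaziridine that delivers the 2S alcohol, gives dimethyl (2S,3E)-2-hydroxy-3-[(4Z)-5-iodo-4-methylpent-4-en-1-ylidene]butanedioate F12. LiOH (1 equiv) in THF/H2O at 0 °C hydrolyses the non-conjugated α-hydroxy ester selectively and returns to the route at 10.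

**Further compounds**
F1 | step 13 | methyl (3R)-3-[(4S,5S)-5-[(2Z,6Z)-1-{[tert-butyl(diphenyl)silyl]oxy}-7-iodo-6-methylhepta-2,6-dien-2-yl]-2,2-dimethyl-1,3-dioxolan-4-yl]-4,4-dimethoxy-2-methylidenebutanoate | I/C=C(/C)CC/C=C(/CO[Si](c1ccccc1)(c1ccccc1)C(C)(C)C)[C@@H]1OC(C)(C)O[C@H]1[C@@H](C(=C)C(=O)OC)C(OC)OC
F2 | step 13 | methyl (3R)-3-[(4S,5S)-5-[(2Z,6Z)-1-{[tert-butyl(diphenyl)silyl]oxy}-7-iodo-6-methylhepta-2,6-dien-2-yl]-2,2-dimethyl-1,3-dioxolan-4-yl]-2-methylidene-4-oxobutanoate | I/C=C(/C)CC/C=C(/CO[Si](c1ccccc1)(c1ccccc1)C(C)(C)C)[C@@H]1OC(C)(C)O[C@H]1[C@@H](C(=C)C(=O)OC)C=O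
F3 | step 13 | 8,9-O-isopropylidene acetal of F4 (3aS,4S,5S,11aR; 6Z,10Z) | C=C1C(=O)O[C@@H]2/C=C(/C)CC/C=C(/CO[Si](c3ccccc3)(c3ccccc3)C(C)(C)C)[C@@H]3OC(C)(C)O[C@H]3[C@@H]12
F4 | step 13 | (3aR,4S,5S,6Z,10Z,11aR)-6-({[tert-butyl(diphenyl)silyl]oxy}methyl)-4,5-dihydroxy-10-methyl-3-methylidene-3a,4,5,8,9,11a-hexahydrocyclodeca[b]furan-2(3H)-one | C=C1C(=O)O[C@@H]2/C=C(/C)CC/C=C(/CO[Si](c3ccccc3)(c3ccccc3)C(C)(C)C)[C@H](O)[C@@H](O)[C@@H]12
F5 | step 9 | (3S,4Z)-4-[(4Z)-5-iodo-4-methylpent-4-en-1-ylidene]-3-[(4-methoxyphenyl)methoxy]oxolan-2-one | O1C/C(=C/CC/C(C)=C\I)[C@H](OCc2ccc(OC)cc2)C1=O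
F6 | step 9 | (2S,3Z,7Z)-3-(hydroxymethyl)-8-iodo-N-methoxy-2-[(4-methoxyphenyl)methoxy]-N,7-dimethylocta-3,7-dienamide | OC/C(=C/CC/C(C)=C\I)[C@H](OCc1ccc(OC)cc1)C(=O)N(C)OC
F7 | step 9 | (2S,3Z,7Z)-3-({[tert-butyl(diphenyl)silyl]oxy}methyl)-8-iodo-N-methoxy-2-[(4-methoxyphenyl)methoxy]-N,7-dimethylocta-3,7-dienamide | CC(C)(C)[Si](c1ccccc1)(c1ccccc1)OC/C(=C/CC/C(C)=C\I)[C@H](OCc1ccc(OC)cc1)C(=O)N(C)OC
F8 | step 9 | (2S,3Z,7Z)-3-({[tert-butyl(diphenyl)silyl]oxy}methyl)-8-iodo-2-[(4-methoxyphenyl)methoxy]-7-methylocta-3,7-dienal | CC(C)(C)[Si](c1ccccc1)(c1ccccc1)OC/C(=C/CC/C(C)=C\I)[C@H](OCc1ccc(OC)cc1)C=O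
F9 | step 9 | methyl (2Z)-4,4-dimethoxy-2-[(tributylstannyl)methyl]but-2-enoate | CCCC[Sn](CCCC)(CCCC)C/C(C(=O)OC)=C\C(OC)OC
F10 | step 9 | methyl (3R,4S,5S,6Z,10Z)-6-({[tert-butyl(diphenyl)silyl]oxy}methyl)-3-(dimethoxymethyl)-4-hydroxy-11-iodo-5-[(4-methoxyphenyl)methoxy]-10-methyl-2-methylideneundeca-6,10-dienoate | I/C=C(/C)CC/C=C(/CO[Si](c1ccccc1)(c1ccccc1)C(C)(C)C)[C@H](OCc1ccc(OC)cc1)[C@@H](O)[C@@H](C(=C)C(=O)OC)C(OC)OC
F11 | step 4 | dimethyl (2E)-2-[(4Z)-5-iodo-4-methylpent-4-en-1-ylidene]butanedioate | COC(=O)/C(CC(=O)OC)=C/CC/C(C)=C\I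
F12 | step 4 | dimethyl (2S,3E)-2-hydroxy-3-[(4Z)-5-iodo-4-methylpent-4-en-1-ylidene]butanedioate | COC(=O)/C(=C/CC/C(C)=C\I)[C@H](O)C(=O)OC
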